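The two halves of the target are the same 2,3-seco-cadinane unit, so one intermediate serves twice. The cyclohexane ring of that unit is read as a Diels–Alder adduct (lactone numbering): C3a–C4–C5–C6 is the diene, C7a–C7 the dienophile, and the C6–C7 and C3a–C7a bonds form in one enantioselective [4+2]. The precursor is a (Z)-dienyl cyclic carbonate, whose terminus C3a already carries the tertiary oxygen and the lactone CH2O, plus a fumaroyl oxazolidinone. The step sets C3a, C6, C7 and C7a; hydrogenation and carbonate collapse give the hydroxy lactone. Dehydration of one portion gives a butenolide acid that acylates the tertiary alcohol of the other; double Stille hydroxymethylation and ester cleavage finish.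

Key step: step 5

Remark: locants follow hexahydro-2-benzofuran-1(3H)-one (C1 lactone C=O, C3 OCH2, C3a carbinol carbon, C6 isopropyl carbon, C7 side-chain carbon, C7a ring-fusion CH); compounds 1, 4, 7, 8, 16 and 24 are taken as purchased.

Step 1
Reactants: 1 3-methylbut-1-yne
Product: 3 (E)-1-iodo-3-methylbut-1-ene, via alkenylalane 2 (not isolated)
Conditions: iBu2AlH, hexane, 50 °C (sealed); then I2, THF, −50 °C → 0 °C
Reagents that add atoms: iodine, II
Why: Syn-hydroalumination of the terminal alkyne puts aluminium on the terminal carbon and iodinolysis of the alkenyl–aluminium bond goes with retention, so only the (E)-iodide should form (hydroalumination–iodination).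

Step 2
Reactants: 3 (E)-1-iodo-3-methylbut-1-ene; 4 prop-2-yn-1-ol
Product: 5 (4E)-6-methylhept-4-en-2-yn-1-ol
Conditions: Pd(PPh3)2Cl2 (2 mol %), CuI (4 mol %), Et3N, THF, rt
Reagents that add atoms: none
Why: Sonogashira coupling of an alkenyl iodide with a terminal alkyne proceeds with retention of the (E)-geometry and tolerates the free alcohol.

Step 3
Reactants: 5 (4E)-6-methylhept-4-en-2-yn-1-ol
Product: 6 (4Z)-4-[(2E)-4-methylpent-2-en-1-ylidene]-1,3-dioxolan-2-one
Conditions: CO2 (10 bar), AgOAc (10 mol %), DBU (1 equiv), toluene, rt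
Reagents that add atoms: carbon dioxide, O=C=O
Why: Silver-catalysed carboxylative cyclisation of a propargylic alcohol: the carbonate oxygen adds 5-exo-dig anti to the silver-bound alkyne and protodemetalation should give the (Z)-alkylidene carbonate, with the ring oxygen cis to the dienyl chain.

Step 4
Reactants: 7 monoethyl fumarate; 8 1,3-oxazolidin-2-one
Product: 10 ethyl (2E)-4-oxo-4-(2-oxo-1,3-oxazolidin-3-yl)but-2-enoate, via mixed pivalic anhydride 9 (not isolated)
Conditions: PivCl, Et3N, THF, −20 °C; then 8, LiCl, rt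
Reagents that add atoms: none
Why: N-acylation of the oxazolidinone through the mixed pivalic anhydride is a standard route to 3-acyl-oxazolidin-2-ones and leaves the (E)-alkene untouched.

Step 5
Reactants: 6 (4Z)-4-[(2E)-4-methylpent-2-en-1-ylidene]-1,3-dioxolan-2-one; 10 ethyl (2E)-4-oxo-4-(2-oxo-1,3-oxazolidin-3-yl)but-2-enoate
Product: 11 ethyl (5S,6S,7R,8S)-2-oxo-6-[(2-oxo-1,3-oxazolidin-3-yl)carbonyl]-8-(propan-2-yl)-1,3-dioxaspiro[4.5]dec-9-ene-7-carboxylate
Conditions: [Cu(L)](SbF6)2 (10 mol %; L = 2,2'-(propane-2,2-diyl)bis[(4S)-4-tert-butyl-4,5-dihydro-1,3-oxazole]), CH2Cl2, 0 °C → rt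
Reagents that add atoms: none
Why: The cationic square-planar divalent-copper bis(oxazoline) complex chelates both imide carbonyls of 10 (s-cis acyl conformer) and the diene adds in a concerted but asynchronous [4+2], the isopropyl-bearing terminus bonding first to the imide beta-carbon while positive charge builds at the oxygen- and alkyl-substituted terminus, which fixes the regiochemistry; the closest known reaction type is the copper–bis(oxazoline)-catalysed Diels–Alder reaction of 3-acyl-oxazolidin-2-ones with 1-acyloxy dienes. The cyclohexene is closed by an intermolecular suprafacial–suprafacial [4+2] cycloaddition that makes the C8–C7 and C5–C6 bonds (later C6–C7 and C3a–C7a). Diene geometry controls C5 and C8: the (Z)-enol carbonate holds the ring oxygen inside and CH2O outside, the (E)-alkene holds isopropyl outside, so isopropyl and CH2O end up cis, and the (E)-dienophile makes the C6 and C7 carbonyl groups trans. Endo orientation of the chelated imide places its carbonyl cis to isopropyl and CH2O, and on the square-planar chelate model the tert-butyl group of the (S,S)-ligand shields the Si face of the imide alpha-carbon, so the diene should add to the Re face and give the (5S,6S,7R,8S) adduct. The step needs regio-, endo- and facial selectivity, secured respectively by the donor pattern of the diene together with bidentate activation of the imide over the ester, by secondary overlap with the chelated imide, and by the C2-symmetric ligand; the inside oxygen slows the reaction but is tied back in the five-membered ring.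

Step 6
Reactants: 11 ethyl (5S,6S,7R,8S)-2-oxo-6-[(2-oxo-1,3-oxazolidin-3-yl)carbonyl]-8-(propan-2-yl)-1,3-dioxaspiro[4.5]dec-9-ene-7-carboxylate
Product: 12 ethyl (5S,6S,7R,8R)-2-oxo-6-[(2-oxo-1,3-oxazolidin-3-yl)carbonyl]-8-(propan-2-yl)-1,3-dioxaspiro[4.5]decane-7-carboxylate
Conditions: H2 (1 atm), Rh/Al2O3 (5 wt %), EtOAc, rt
Reagents that add atoms: none
Why: Catalytic hydrogenation of the only C=C bond creates no stereocentre, and rhodium on alumina is chosen because it should not hydrogenolyse the allylic C–O bond of the carbonate.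

Step 7
Reactants: 12 ethyl (5S,6S,7R,8R)-2-oxo-6-[(2-oxo-1,3-oxazolidin-3-yl)carbonyl]-8-(propan-2-yl)-1,3-dioxaspiro[4.5]decane-7-carboxylate
Product: 14 (3aS,6R,7R,7aS)-3a-hydroxy-1-oxo-6-(propan-2-yl)octahydro-2-benzofuran-7-carboxylic acid, via dihydroxy diacid 13 (not isolated)
Conditions: LiOH, H2O2, THF/H2O, 0 °C; aq Na2SO3; then LiOH, rt; then 1 M HCl, pH 2
Reagents that add atoms: lithium hydroxide, [Li+].[OH-]
Why: Hydroperoxide cleaves the imide at its exocyclic carbonyl, hydroxide hydrolyses the cyclic carbonate and the ethyl ester, and on acidification the cis-disposed CH2OH and C7a carboxyl groups close the gamma-lactone (lactonisation), no stereocentre being touched because C7 already sits trans to both neighbours.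

Step 8
Reactants: 14 (3aS,6R,7R,7aS)-3a-hydroxy-1-oxo-6-(propan-2-yl)octahydro-2-benzofuran-7-carboxylic acid
Product: 15 (3aS,6R,7R,7aS)-3a-hydroxy-7-(hydroxymethyl)-6-(propan-2-yl)hexahydro-2-benzofuran-1(3H)-one
Conditions: BH3·SMe2, THF, 0 °C → rt; MeOH
Reagents that add atoms: none
Why: Borane reduces a free carboxylic acid through its acyloxyborane much faster than a lactone, so only the C7 acid should be reduced (chemoselective borane reduction).

Step 9
Reactants: 16 tert-butyl (triphenyl-λ5-phosphanylidene)acetate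
Product: 17 tert-butyl bromo(triphenyl-λ5-phosphanylidene)acetate
Conditions: NBS, CH2Cl2, −20 °C → rt
Reagents that add atoms: N-bromosuccinimide, O=C1CCC(=O)N1Br
Why: Electrophilic bromination of the stabilised ylide at carbon, followed by deprotonation of the bromophosphonium ion by succinimide anion, gives the alpha-bromo ylide (halogenation of an ester-stabilised phosphorane).

Step 10
Reactants: 15 (3aS,6R,7R,7aS)-3a-hydroxy-7-(hydroxymethyl)-6-(propan-2-yl)hexahydro-2-benzofuran-1(3H)-one; 17 tert-butyl bromo(triphenyl-λ5-phosphanylidene)acetate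
Product: 19 tert-butyl (2Z)-2-bromo-3-[(3aS,6R,7R,7aS)-3a-hydroxy-1-oxo-6-(propan-2-yl)octahydro-2-benzofuran-7-yl]prop-2-enoate, via aldehyde 18 (not isolated)
Conditions: Dess–Martin periodinane, NaHCO3, ClCH2CH2Cl, rt; then 17, 60 °C
Reagents that add atoms: none
Why: Dess–Martin oxidation of the primary alcohol (the tertiary one is inert) is followed in the same flask by Wittig olefination with the stabilised bromo ylide, which places the ester trans to the ring carbon and so should give the (Z)-2-bromoacrylate, while C7 keeps its preferred trans,trans configuration.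

Step 11
Reactants: 19 tert-butyl (2Z)-2-bromo-3-[(3aS,6R,7R,7aS)-3a-hydroxy-1-oxo-6-(propan-2-yl)octahydro-2-benzofuran-7-yl]prop-2-enoate
Product: 20 tert-butyl (2Z)-2-bromo-3-[(6R,7S)-1-oxo-6-(propan-2-yl)-1,3,4,5,6,7-hexahydro-2-benzofuran-7-yl]prop-2-enoate
Conditions: Burgess reagent, toluene, 70 °C
Reagents that add atoms: none
Why: Burgess dehydration is a syn-elimination through the sulfamate ester, and the C7a hydrogen is cis to the C3a oxygen and the most acidic syn hydrogen, so the conjugated butenolide should form with C6 and C7 untouched.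

Step 12
Reactants: 20 tert-butyl (2Z)-2-bromo-3-[(6R,7S)-1-oxo-6-(propan-2-yl)-1,3,4,5,6,7-hexahydro-2-benzofuran-7-yl]prop-2-enoate
Product: 21 (2Z)-2-bromo-3-[(6R,7S)-1-oxo-6-(propan-2-yl)-1,3,4,5,6,7-hexahydro-2-benzofuran-7-yl]prop-2-enoic acid
Conditions: CF3CO2H/CH2Cl2 1:4, 0 °C → rt
Reagents that add atoms: none
Why: Acidolysis of the tert-butyl ester through the tert-butyl cation leaves the butenolide and the alkenyl bromide intact.

Step 13
Reactants: 21 (2Z)-2-bromo-3-[(6R,7S)-1-oxo-6-(propan-2-yl)-1,3,4,5,6,7-hexahydro-2-benzofuran-7-yl]prop-2-enoic acid; 19 tert-butyl (2Z)-2-bromo-3-[(3aS,6R,7R,7aS)-3a-hydroxy-1-oxo-6-(propan-2-yl)octahydro-2-benzofuran-7-yl]prop-2-enoate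
Product: 23 (3aS,6R,7R,7aS)-7-[(1Z)-2-bromo-3-tert-butoxy-3-oxoprop-1-en-1-yl]-1-oxo-6-(propan-2-yl)octahydro-2-benzofuran-3a-yl (2Z)-2-bromo-3-[(6R,7S)-1-oxo-6-(propan-2-yl)-1,3,4,5,6,7-hexahydro-2-benzofuran-7-yl]prop-2-enoate, via mixed trichlorobenzoic anhydride 22 (not isolated)
Conditions: 2,4,6-Cl3C6H2COCl, Et3N, THF, rt; then 19, DMAP, toluene, rt → 50 °C
Reagents that add atoms: none
Why: Yamaguchi esterification: DMAP turns the mixed anhydride into an acylpyridinium ion electrophilic enough for the tertiary alcohol, and neither partner carries another free OH or CO2H group.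

Step 14
Reactants: 23 the dibromo diester of step 13; 24 (tributylstannyl)methanol
Product: 25 (3aS,6R,7S,7aS)-7-[(1E)-3-tert-butoxy-2-(hydroxymethyl)-3-oxoprop-1-en-1-yl]-1-oxo-6-(propan-2-yl)octahydro-2-benzofuran-3a-yl (2E)-2-(hydroxymethyl)-3-[(6R,7S)-1-oxo-6-(propan-2-yl)-1,3,4,5,6,7-hexahydro-2-benzofuran-7-yl]prop-2-enoate
Conditions: 24 (2.5 equiv), Pd(PPh3)4 (10 mol %), 1,4-dioxane, 90 °C
Reagents that add atoms: (tributylstannyl)methanol (the second equivalent of 24, one being consumed per alkenyl bromide), OC[Sn](CCCC)(CCCC)CCCC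
Why: Twofold Stille coupling transfers one hydroxymethyl group from one equivalent of stannane 24 to each of the two alkenyl bromides with retention of alkene geometry, so each (Z)-bromide should become the (E)-2-(hydroxymethyl)acrylate.

Step 15
Reactants: 25 the bis(hydroxymethyl) tert-butyl ester of step 14
Product: 26 the target, (2E)-2-(hydroxymethyl)-3-[(3aS,6R,7S,7aS)-3a-{[(2E)-2-(hydroxymethyl)-3-[(6R,7S)-1-oxo-6-(propan-2-yl)-1,3,4,5,6,7-hexahydro-2-benzofuran-7-yl]prop-2-enoyl]oxy}-1-oxo-6-(propan-2-yl)octahydro-2-benzofuran-7-yl]prop-2-enoic acid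
Conditions: CF3CO2H/CH2Cl2 1:4, 0 °C → rt
Reagents that add atoms: none
Why: Acidolysis removes the tert-butyl ester, while the tertiary ester at C3a should resist ionisation because its cation would be destabilised by the adjacent lactone carbonyl and acyloxymethyl groups.

Compound list
1 | 3-methylbut-1-yne | CC(C)C#C | starting material
2 | (E)-diisobutyl(3-methylbut-1-en-1-yl)alane (not isolated) | CC(C)/C=C/[Al](CC(C)C)CC(C)C | intermediate
3 | (E)-1-iodo-3-methylbut-1-ene | CC(C)/C=C/I | intermediate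
4 | prop-2-yn-1-ol | OCC#C | starting material
5 | (4E)-6-methylhept-4-en-2-yn-1-ol | CC(C)/C=C/C#CCO | intermediate
6 | (4Z)-4-[(2E)-4-methylpent-2-en-1-ylidene]-1,3-dioxolan-2-one | CC(C)/C=C/C=C1/COC(=O)O1 | intermediate
7 | monoethyl fumarate, (2E)-4-ethoxy-4-oxobut-2-enoic acid | CCOC(=O)/C=C/C(=O)O | starting material
8 | 1,3-oxazolidin-2-one | O=C1NCCO1 | starting material
9 | (2E)-4-ethoxy-4-oxobut-2-enoic pivalic anhydride (not isolated) | CCOC(=O)/C=C/C(=O)OC(=O)C(C)(C)C | intermediate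
10 | ethyl (2E)-4-oxo-4-(2-oxo-1,3-oxazolidin-3-yl)but-2-enoate | CCOC(=O)/C=C/C(=O)N1CCOC1=O | intermediate
11 | ethyl (5S,6S,7R,8S)-2-oxo-6-[(2-oxo-1,3-oxazolidin-3-yl)carbonyl]-8-(propan-2-yl)-1,3-dioxaspiro[4.5]dec-9-ene-7-carboxylate | CC(C)[C@H]1C=C[C@@]2(COC(=O)O2)[C@@H](C(=O)N3CCOC3=O)[C@@H]1C(=O)OCC | intermediate
12 | ethyl (5S,6S,7R,8R)-2-oxo-6-[(2-oxo-1,3-oxazolidin-3-yl)carbonyl]-8-(propan-2-yl)-1,3-dioxaspiro[4.5]decane-7-carboxylate | CC(C)[C@H]1CC[C@@]2(COC(=O)O2)[C@@H](C(=O)N3CCOC3=O)[C@@H]1C(=O)OCC | intermediate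
13 | (1R,2S,3S,6R)-3-hydroxy-3-(hydroxymethyl)-6-(propan-2-yl)cyclohexane-1,2-dicarboxylic acid (not isolated) | CC(C)[C@H]1CC[C@@](O)(CO)[C@@H](C(=O)O)[C@@H]1C(=O)O | intermediate
14 | (3aS,6R,7R,7aS)-3a-hydroxy-1-oxo-6-(propan-2-yl)octahydro-2-benzofuran-7-carboxylic acid | CC(C)[C@H]1CC[C@@]2(O)COC(=O)[C@H]2[C@@H]1C(=O)O | intermediate
15 | (3aS,6R,7R,7aS)-3a-hydroxy-7-(hydroxymethyl)-6-(propan-2-yl)hexahydro-2-benzofuran-1(3H)-one | CC(C)[C@H]1CC[C@@]2(O)COC(=O)[C@H]2[C@@H]1CO | intermediate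
16 | tert-butyl (triphenyl-λ5-phosphanylidene)acetate | CC(C)(C)OC(=O)C=P(c1ccccc1)(c1ccccc1)c1ccccc1 | starting material
17 | tert-butyl bromo(triphenyl-λ5-phosphanylidene)acetate | CC(C)(C)OC(=O)C(Br)=P(c1ccccc1)(c1ccccc1)c1ccccc1 | intermediate
18 | (3aS,6R,7R,7aS)-3a-hydroxy-1-oxo-6-(propan-2-yl)octahydro-2-benzofuran-7-carbaldehyde (not isolated) | CC(C)[C@H]1CC[C@@]2(O)COC(=O)[C@H]2[C@@H]1C=O | intermediate
19 | tert-butyl (2Z)-2-bromo-3-[(3aS,6R,7R,7aS)-3a-hydroxy-1-oxo-6-(propan-2-yl)octahydro-2-benzofuran-7-yl]prop-2-enoate | CC(C)[C@H]1CC[C@@]2(O)COC(=O)[C@H]2[C@@H]1/C=C(\Br)C(=O)OC(C)(C)C | intermediate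
20 | tert-butyl (2Z)-2-bromo-3-[(6R,7S)-1-oxo-6-(propan-2-yl)-1,3,4,5,6,7-hexahydro-2-benzofuran-7-yl]prop-2-enoate | CC(C)(C)OC(=O)/C(Br)=C/[C@H]1C2=C(CC[C@@H]1C(C)C)COC2=O | intermediate
21 | (2Z)-2-bromo-3-[(6R,7S)-1-oxo-6-(propan-2-yl)-1,3,4,5,6,7-hexahydro-2-benzofuran-7-yl]prop-2-enoic acid | OC(=O)/C(Br)=C/[C@H]1C2=C(CC[C@@H]1C(C)C)COC2=O | intermediate
22 | mixed anhydride of 21 with 2,4,6-trichlorobenzoic acid (not isolated) | O=C(OC(=O)/C(Br)=C/[C@H]1C2=C(CC[C@@H]1C(C)C)COC2=O)c1c(Cl)cc(Cl)cc1Cl | intermediate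
23 | (3aS,6R,7R,7aS)-7-[(1Z)-2-bromo-3-tert-butoxy-3-oxoprop-1-en-1-yl]-1-oxo-6-(propan-2-yl)octahydro-2-benzofuran-3a-yl (2Z)-2-bromo-3-[(6R,7S)-1-oxo-6-(propan-2-yl)-1,3,4,5,6,7-hexahydro-2-benzofuran-7-yl]prop-2-enoate | CC(C)[C@H]1CC[C@@]2(OC(=O)/C(Br)=C/[C@H]3C4=C(CC[C@@H]3C(C)C)COC4=O)COC(=O)[C@H]2[C@@H]1/C=C(\Br)C(=O)OC(C)(C)C | intermediate
24 | (tributylstannyl)methanol | OC[Sn](CCCC)(CCCC)CCCC | starting material
25 | (3aS,6R,7S,7aS)-7-[(1E)-3-tert-butoxy-2-(hydroxymethyl)-3-oxoprop-1-en-1-yl]-1-oxo-6-(propan-2-yl)octahydro-2-benzofuran-3a-yl (2E)-2-(hydroxymethyl)-3-[(6R,7S)-1-oxo-6-(propan-2-yl)-1,3,4,5,6,7-hexahydro-2-benzofuran-7-yl]prop-2-enoate | CC(C)[C@H]1CC[C@@]2(OC(=O)/C(=C/[C@H]3C4=C(CC[C@@H]3C(C)C)COC4=O)CO)COC(=O)[C@H]2[C@@H]1/C=C(\CO)C(=O)OC(C)(C)C | intermediate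
26 | CNP0238371.2, (2E)-2-(hydroxymethyl)-3-[(3aS,6R,7S,7aS)-3a-{[(2E)-2-(hydroxymethyl)-3-[(6R,7S)-1-oxo-6-(propan-2-yl)-1,3,4,5,6,7-hexahydro-2-benzofuran-7-yl]prop-2-enoyl]oxy}-1-oxo-6-(propan-2-yl)octahydro-2-benzofuran-7-yl]prop-2-enoic acid | CC(C)[C@H]1CC[C@@]2(OC(=O)/C(=C/[C@H]3C4=C(CC[C@@H]3C(C)C)COC4=O)CO)COC(=O)[C@H]2[C@@H]1/C=C(\CO)C(=O)O | target

Total step count: 15. Longest linear sequence: 13 steps (steps 1–3, 5–8, 10–15); steps 4 and 9 are side branches.

Steps most likely to fail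

Step 5 (cycloaddition). The inside ring oxygen disfavours the s-cis diene, so Lewis-acid decomposition of the enol carbonate may outrun cycloaddition, or endo and facial control may erode under the mild copper catalyst. The fallback replaces catalyst control by auxiliary control with a much stronger chelating aluminium Lewis acid. It sets out from 7 and 6 and comes back at 14. Acid 7 is coupled with purchased (4R)-4-benzyl-1,3-oxazolidin-2-one through the pivalic mixed anhydride to give (4R)-4-benzyl-3-[(2E)-4-ethoxy-4-oxobut-2-enoyl]-1,3-oxazolidin-2-one F1. With Et2AlCl (1.4 equiv, CH2Cl2, −78 °C) the cationic aluminium chelate of F1 should add diene 6 endo on the Re face of the imide alpha-carbon, the benzyl group shielding the Si face, to give ethyl (5S,6S,7R,8S)-6-{[(4R)-4-benzyl-2-oxo-1,3-oxazolidin-3-yl]carbonyl}-2-oxo-8-(propan-2-yl)-1,3-dioxaspiro[4.5]dec-9-ene-7-carboxylate F2. Hydrogenation over Rh/Al2O3 gives the decane analogue ethyl (5S,6S,7R,8R)-6-{[(4R)-4-benzyl-2-oxo-1,3-oxazolidin-3-yl]carbonyl}-2-oxo-8-(propan-2-yl)-1,3-dioxaspiro[4.5]decane-7-carboxylate F3, and LiOH/H2O2 followed by acidification as in step 7 returns lactone acid 14.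

Step 13 (esterification). Acylation of the hindered tertiary alcohol may not compete with base-induced beta-elimination of the newly formed beta-acyloxy lactone or with decay of the activated acid. The fallback builds the enoate on the alcohol by olefination instead of acylating with the complete acid. It sets out from 19 and 15 and comes back at 23. Alcohol 19 is acylated with the small, highly reactive bromoacetyl bromide (pyridine, CH2Cl2, 0 °C) to give tert-butyl (2Z)-2-bromo-3-[(3aS,6R,7R,7aS)-3a-[(bromoacetyl)oxy]-1-oxo-6-(propan-2-yl)octahydro-2-benzofuran-7-yl]prop-2-enoate F4. PPh3 in toluene gives the phosphonium bromide of F4 F5, aqueous Na2CO3 the stabilised ylide F6, and NBS (as in step 9) the alpha-bromo ylide F7. In parallel, alcohol 15 is oxidised to aldehyde 18, which is isolated this time and dehydrated with Burgess reagent to (6R,7R)-1-oxo-6-(propan-2-yl)-1,3,4,5,6,7-hexahydro-2-benzofuran-7-carbaldehyde F8. Wittig reaction of F7 with F8 (toluene, 60 °C) should give dibromide 23 with the (Z)-bromoacrylate geometry.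

Step 3 (carboxylative cyclisation). A primary propargylic alcohol has no gem-dialkyl assistance, so the reaction may stall at the open carbonate salt or divert to Meyer–Schuster-type enone formation. The fallback is a two-step gold route that carries the carbonate carbon in the substrate. It sets out from 5 and comes back at 6. Alcohol 5 is converted with Boc2O and catalytic DMAP into tert-butyl (4E)-6-methylhept-4-en-2-yn-1-yl carbonate F9. Catalytic Ph3PAuNTf2 (monovalent gold, CH2Cl2, rt) should then induce anti 5-exo-dig attack of the carbonate carbonyl oxygen on the alkyne with loss of the tert-butyl group, giving the (Z)-alkylidene carbonate 6.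

Further compounds
F1 | step 5 | (4R)-4-benzyl-3-[(2E)-4-ethoxy-4-oxobut-2-enoyl]-1,3-oxazolidin-2-one | CCOC(=O)/C=C/C(=O)N1[C@H](Cc2ccccc2)COC1=O
F2 | step 5 | ethyl (5S,6S,7R,8S)-6-{[(4R)-4-benzyl-2-oxo-1,3-oxazolidin-3-yl]carbonyl}-2-oxo-8-(propan-2-yl)-1,3-dioxaspiro[4.5]dec-9-ene-7-carboxylate | CC(C)[C@H]1C=C[C@@]2(COC(=O)O2)[C@@H](C(=O)N3[C@H](Cc4ccccc4)COC3=O)[C@@H]1C(=O)OCC
F3 | step 5 | ethyl (5S,6S,7R,8R)-6-{[(4R)-4-benzyl-2-oxo-1,3-oxazolidin-3-yl]carbonyl}-2-oxo-8-(propan-2-yl)-1,3-dioxaspiro[4.5]decane-7-carboxylate | CC(C)[C@H]1CC[C@@]2(COC(=O)O2)[C@@H](C(=O)N3[C@H](Cc4ccccc4)COC3=O)[C@@H]1C(=O)OCC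
F4 | step 13 | tert-butyl (2Z)-2-bromo-3-[(3aS,6R,7R,7aS)-3a-[(bromoacetyl)oxy]-1-oxo-6-(propan-2-yl)octahydro-2-benzofuran-7-yl]prop-2-enoate | CC(C)[C@H]1CC[C@@]2(OC(=O)CBr)COC(=O)[C@H]2[C@@H]1/C=C(\Br)C(=O)OC(C)(C)C
F5 | step 13 | phosphonium bromide of F4, [2-oxo-2-(lactone-3a-yloxy)ethyl]triphenylphosphonium bromide | CC(C)[C@H]1CC[C@@]2(OC(=O)C[P+](c3ccccc3)(c3ccccc3)c3ccccc3)COC(=O)[C@H]2[C@@H]1/C=C(\Br)C(=O)OC(C)(C)C.[Br-]
F6 | step 13 | stabilised ylide, lactone-3a-yl (triphenyl-λ5-phosphanylidene)acetate | CC(C)[C@H]1CC[C@@]2(OC(=O)C=P(c3ccccc3)(c3ccccc3)c3ccccc3)COC(=O)[C@H]2[C@@H]1/C=C(\Br)C(=O)OC(C)(C)C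
F7 | step 13 | alpha-bromo ylide, lactone-3a-yl bromo(triphenyl-λ5-phosphanylidene)acetate | CC(C)[C@H]1CC[C@@]2(OC(=O)C(Br)=P(c3ccccc3)(c3ccccc3)c3ccccc3)COC(=O)[C@H]2[C@@H]1/C=C(\Br)C(=O)OC(C)(C)C
F8 | step 13 | (6R,7R)-1-oxo-6-(propan-2-yl)-1,3,4,5,6,7-hexahydro-2-benzofuran-7-carbaldehyde | O=C[C@H]1C2=C(CC[C@@H]1C(C)C)COC2=O
F9 | step 3 | tert-butyl (4E)-6-methylhept-4-en-2-yn-1-yl carbonate | CC(C)/C=C/C#CCOC(=O)OC(C)(C)C
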